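**Retrosynthetic overview**
1. Target ⇐ removal of two MOM groups ⇐ ring C closed last by Mitsunobu etherification of an (R) phenol/primary alcohol; C-3 is set just before by Ru-catalysed hydrogenation with dynamic kinetic resolution of a racemising α-aryl aldehyde (handled as its lactol).
2. Lactol ⇐ a 3-aryl coumarin that already carries ring D and the prenyl group (1,4- then 1,2-hydride reduction).
3. Key disconnection: that pyranocoumarin ⇐ three components in one flask (a ring B benzofuranone, a prenylated ring A salicylaldehyde, a C5 enal) by Knoevenagel condensation, lactone transposition (pyranone ring = ring C at lactone level) and phenol–enal annulation (ring D).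
4. The two aryl components come from a dimethoxyphenylacetic acid (demethylation/lactonisation, MOM) and a bromodihydroxybenzaldehyde (MOM, Stille prenylation).
5. Ring order: A and B are bought; pyranone C, then D, in the key step; C is opened at the diol stage to set C-3 and re-closed as the chroman ether.

Assumption: the [C@@H] centre is C-3 of the chroman and is R (CIP order CH2O > aryl > CH2Ar > H); all four purchased building blocks are taken as catalogue chemicals.

**Route**

Step 1
Reactants: 1 2-(2,4-dimethoxyphenyl)acetic acid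
Product: 2 6-hydroxy-1-benzofuran-2(3H)-one
Conditions: 48 % aq. HBr, AcOH, reflux, 6 h
Reagents that add atoms: none
Why: Acidic aryl methyl ether cleavage (bromide attacks the protonated ethers) frees both phenols, and the ortho-hydroxy acid closes under the same conditions to the five-membered aryl lactone (intramolecular Fischer esterification); no stereocentre.

Step 2
Reactants: 2 6-hydroxy-1-benzofuran-2(3H)-one
Product: 3 6-(methoxymethoxy)-1-benzofuran-2(3H)-one
Conditions: MOMCl (1.2 equiv), i-Pr2NEt (1.5 equiv), CH2Cl2, 0 °C → rt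
Reagents that add atoms: chloromethyl methyl ether, COCCl
Why: Williamson-type MOM protection of the free phenol by the oxocarbenium-like chloromethyl ether under a hindered amine base that neither opens the aryl lactone nor enolises it appreciably; no stereocentre.

Step 3
Reactants: 4 5-bromo-2,4-dihydroxybenzaldehyde
Product: 5 5-bromo-2-hydroxy-4-(methoxymethoxy)benzaldehyde
Conditions: MOMCl (1.05 equiv), K2CO3 (1.1 equiv), acetone, 0 °C → rt
Reagents that add atoms: chloromethyl methyl ether, COCCl
Why: Regioselective Williamson-type MOM protection, because the 2-OH is locked in the hydrogen bond to the aldehyde and only the more acidic, unchelated 4-OH is alkylated; no stereocentre.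

Step 4
Reactants: 5 5-bromo-2-hydroxy-4-(methoxymethoxy)benzaldehyde; 6 tributyl(3-methylbut-2-en-1-yl)stannane
Product: 7 2-hydroxy-4-(methoxymethoxy)-5-(3-methylbut-2-en-1-yl)benzaldehyde
Conditions: Pd(PPh3)4 (5 mol %), DMF, 100 °C
Reagents that add atoms: none
Why: Stille cross-coupling (oxidative addition of zerovalent palladium to the aryl bromide, transmetalation of the allylic stannane at its α-carbon, reductive elimination) puts the linear prenyl group on the brominated carbon, the future C-6 of the chroman, and tolerates the free phenol and the aldehyde; no stereocentre.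

Step 5 (key step)
Reactants: 3 6-(methoxymethoxy)-1-benzofuran-2(3H)-one; 7 2-hydroxy-4-(methoxymethoxy)-5-(3-methylbut-2-en-1-yl)benzaldehyde; 8 3-methylbut-2-enal
Product: 11 7-(methoxymethoxy)-3-[5-(methoxymethoxy)-2,2-dimethyl-2H-chromen-8-yl]-6-(3-methylbut-2-en-1-yl)-2H-chromen-2-one, via arylidene benzofuranone 9 (not isolated), via hydroxyphenyl coumarin 10 (not isolated)
Conditions: 3 + 7 (1:1), Et3N (0.5 equiv), pyridine, 4 Å molecular sieves, 80 °C, 3 h; then 8 (3 equiv), 140 °C (sealed tube), 16 h
Reagents that add atoms: none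
Why: Proposed new method: a one-pot merger of three individually known events, namely Knoevenagel condensation of the acidic lactone CH2 of 3 with aldehyde 7, acyl transfer in the (Z)-arylidene lactone 9 from the ring B phenol oxygen to the neighbouring ring A phenol (intramolecular transesterification that turns the five-membered aryl ester into the conjugated coumarin 10 and uncovers exactly one phenol, on ring B), and pyridine-mediated annulation of that phenol with enal 8 at its only free ortho carbon (C-attack on the aldehyde, loss of water to the ortho-quinone methide, oxa-6π electrocyclisation), so that the pyranone ring and ring D both close in one flask; the closest known reactions are the 2-coumaranone/salicylaldehyde route to 3-(2-hydroxyphenyl)coumarins and the thermal phenol/3-methylbut-2-enal chromene synthesis, and no stereocentre is formed.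

Step 6
Reactants: 11 7-(methoxymethoxy)-3-[5-(methoxymethoxy)-2,2-dimethyl-2H-chromen-8-yl]-6-(3-methylbut-2-en-1-yl)-2H-chromen-2-one
Product: 13 7-(methoxymethoxy)-3-[5-(methoxymethoxy)-2,2-dimethyl-2H-chromen-8-yl]-6-(3-methylbut-2-en-1-yl)-3,4-dihydro-2H-chromen-2-ol (racemic; mixture of anomers), via dihydrocoumarin 12 (not isolated)
Conditions: [(Ph3P)CuH]6 (5 mol % Cu), (EtO)2MeSiH (1.5 equiv), t-BuOH (1.5 equiv), toluene, rt; then i-Bu2AlH (2.5 equiv), −78 °C; aq. KNaC4H4O6 work-up
Reagents that add atoms: none
Why: Copper hydride conjugate reduction (1,4-hydride delivery to C-4 of the unsaturated lactone, protonation of the copper enolate by t-BuOH) is selective for the enoate over the prenyl and ring D alkenes, and i-Bu2AlH at low temperature then stops at the aluminium acetal and gives the lactol (partial lactone reduction); C-3 is formed racemic here and is set in step 7.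

Step 7
Reactants: 13 7-(methoxymethoxy)-3-[5-(methoxymethoxy)-2,2-dimethyl-2H-chromen-8-yl]-6-(3-methylbut-2-en-1-yl)-3,4-dihydro-2H-chromen-2-ol
Product: 15 2-[(2R)-3-hydroxy-2-[5-(methoxymethoxy)-2,2-dimethyl-2H-chromen-8-yl]propyl]-5-(methoxymethoxy)-4-(3-methylbut-2-en-1-yl)phenol, via hydroxy aldehyde 14 (not isolated)
Conditions: RuCl2[(R)-DMM-SDP][(S,S)-DACH] (1 mol %; DMM-SDP = 7,7'-bis[bis(4-methoxy-3,5-dimethylphenyl)phosphanyl]-1,1'-spirobiindane, DACH = trans-cyclohexane-1,2-diamine), KOtBu (1.3 equiv), H2 (50 atm), i-PrOH, rt; neutralised with 1 M HCl at 0 °C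
Reagents that add atoms: none
Why: Asymmetric hydrogenation with dynamic kinetic resolution (Noyori-type outer-sphere C=O reduction by a divalent ruthenium diphosphine–diamine hydride): base opens the lactol to the α-aryl aldehyde 14, which racemises through its enolate faster than it is reduced, and the chiral catalyst reduces one enantiomer preferentially, fixing C-3 as R without touching any C=C bond; the hand of the complex is confirmed on the first run by chiral HPLC against the racemic diol, and the mirror-image complex is used if the sense is opposite.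

Step 8
Reactants: 15 2-[(2R)-3-hydroxy-2-[5-(methoxymethoxy)-2,2-dimethyl-2H-chromen-8-yl]propyl]-5-(methoxymethoxy)-4-(3-methylbut-2-en-1-yl)phenol
Product: 16 (3R)-7-(methoxymethoxy)-3-[5-(methoxymethoxy)-2,2-dimethyl-2H-chromen-8-yl]-6-(3-methylbut-2-en-1-yl)-3,4-dihydro-2H-chromene
Conditions: PPh3 (1.3 equiv), DIAD (1.3 equiv), THF, 0 °C → rt
Reagents that add atoms: none
Why: Intramolecular Mitsunobu etherification (the primary alcohol is activated as its alkoxyphosphonium ion and displaced by the only free phenol in a 6-exo-tet SN2 step) closes ring C, and the stereocentre, one carbon away from the reacting CH2, is untouched.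

Step 9
Reactants: 16 (3R)-7-(methoxymethoxy)-3-[5-(methoxymethoxy)-2,2-dimethyl-2H-chromen-8-yl]-6-(3-methylbut-2-en-1-yl)-3,4-dihydro-2H-chromene
Product: 17 8-[(3R)-7-hydroxy-6-(3-methylbut-2-en-1-yl)-3,4-dihydro-2H-chromen-3-yl]-2,2-dimethyl-2H-chromen-5-ol
Conditions: HCl (3 M in MeOH), 40 °C, 2 h
Reagents that add atoms: none
Why: Acid-catalysed acetal exchange with methanol removes both MOM groups under conditions mild enough to spare the 2,2-dimethylchromene, the ortho-prenylphenol and the non-epimerisable C-3 centre.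

**Compound list**
1 | 2-(2,4-dimethoxyphenyl)acetic acid | COc1ccc(CC(=O)O)c(OC)c1 | starting material
2 | 6-hydroxy-1-benzofuran-2(3H)-one | O=C1Cc2ccc(O)cc2O1 | intermediate
3 | 6-(methoxymethoxy)-1-benzofuran-2(3H)-one | O=C1Cc2ccc(OCOC)cc2O1 | intermediate
4 | 5-bromo-2,4-dihydroxybenzaldehyde | O=Cc1cc(Br)c(O)cc1O | starting material
5 | 5-bromo-2-hydroxy-4-(methoxymethoxy)benzaldehyde | O=Cc1cc(Br)c(OCOC)cc1O | intermediate
6 | tributyl(3-methylbut-2-en-1-yl)stannane | CCCC[Sn](CCCC)(CCCC)CC=C(C)C | starting material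
7 | 2-hydroxy-4-(methoxymethoxy)-5-(3-methylbut-2-en-1-yl)benzaldehyde | O=Cc1cc(CC=C(C)C)c(OCOC)cc1O | intermediate
8 | 3-methylbut-2-enal | CC(C)=CC=O | starting material
9 | (3Z)-3-[2-hydroxy-4-(methoxymethoxy)-5-(3-methylbut-2-en-1-yl)benzylidene]-6-(methoxymethoxy)-1-benzofuran-2(3H)-one (equilibrates with the E isomer) | O=C1Oc2cc(OCOC)ccc2/C1=C/c1cc(CC=C(C)C)c(OCOC)cc1O | intermediate (not isolated)
10 | 3-[2-hydroxy-4-(methoxymethoxy)phenyl]-7-(methoxymethoxy)-6-(3-methylbut-2-en-1-yl)-2H-chromen-2-one | O=c1oc2cc(OCOC)c(CC=C(C)C)cc2cc1-c1ccc(OCOC)cc1O | intermediate (not isolated)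
11 | 7-(methoxymethoxy)-3-[5-(methoxymethoxy)-2,2-dimethyl-2H-chromen-8-yl]-6-(3-methylbut-2-en-1-yl)-2H-chromen-2-one | O=c1oc2cc(OCOC)c(CC=C(C)C)cc2cc1-c1ccc(OCOC)c2c1OC(C)(C)C=C2 | intermediate
12 | 7-(methoxymethoxy)-3-[5-(methoxymethoxy)-2,2-dimethyl-2H-chromen-8-yl]-6-(3-methylbut-2-en-1-yl)-3,4-dihydro-2H-chromen-2-one (racemic) | O=C1Oc2cc(OCOC)c(CC=C(C)C)cc2CC1c1ccc(OCOC)c2c1OC(C)(C)C=C2 | intermediate (not isolated)
13 | 7-(methoxymethoxy)-3-[5-(methoxymethoxy)-2,2-dimethyl-2H-chromen-8-yl]-6-(3-methylbut-2-en-1-yl)-3,4-dihydro-2H-chromen-2-ol (racemic, both anomers) | OC1Oc2cc(OCOC)c(CC=C(C)C)cc2CC1c1ccc(OCOC)c2c1OC(C)(C)C=C2 | intermediate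
14 | 3-[2-hydroxy-4-(methoxymethoxy)-5-(3-methylbut-2-en-1-yl)phenyl]-2-[5-(methoxymethoxy)-2,2-dimethyl-2H-chromen-8-yl]propanal (racemising) | O=CC(Cc1cc(CC=C(C)C)c(OCOC)cc1O)c1ccc(OCOC)c2c1OC(C)(C)C=C2 | intermediate (not isolated)
15 | 2-[(2R)-3-hydroxy-2-[5-(methoxymethoxy)-2,2-dimethyl-2H-chromen-8-yl]propyl]-5-(methoxymethoxy)-4-(3-methylbut-2-en-1-yl)phenol | OC[C@@H](c1ccc(OCOC)c2c1OC(C)(C)C=C2)Cc1cc(CC=C(C)C)c(OCOC)cc1O | intermediate
16 | (3R)-7-(methoxymethoxy)-3-[5-(methoxymethoxy)-2,2-dimethyl-2H-chromen-8-yl]-6-(3-methylbut-2-en-1-yl)-3,4-dihydro-2H-chromene | CC(C)=CCc1cc2c(cc1OCOC)OC[C@@H](c1ccc(OCOC)c3c1OC(C)(C)C=C3)C2 | intermediate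
17 | 8-[(3R)-7-hydroxy-6-(3-methylbut-2-en-1-yl)-3,4-dihydro-2H-chromen-3-yl]-2,2-dimethyl-2H-chromen-5-ol | CC(C)=CCc1cc2c(cc1O)OC[C@@H](c1ccc(O)c3c1OC(C)(C)C=C3)C2 | target

**Step count and risks**
Total step count: 9. Longest linear sequence: 7 (steps 1, 2, 5, 6, 7, 8, 9; the branch through steps 3 and 4 is equally long).

Most at risk is step 5, because the annulation with 8 must occur at the crowded carbon between the phenol and the MOM ether. If it stalls, the fallback sets out from 3 and 7: the Et3N/pyridine condensation is stopped at 80 °C and the hydroxyphenyl coumarin 10 is isolated. Its only phenol is O-alkylated with 3-chloro-3-methylbut-1-yne (K2CO3, KI, CuI cat., acetone, reflux) to the aryl 1,1-dimethylpropargyl ether 7-(methoxymethoxy)-3-[4-(methoxymethoxy)-2-(2-methylbut-3-yn-2-yloxy)phenyl]-6-(3-methylbut-2-en-1-yl)-2H-chromen-2-one F1. Heating F1 in o-xylene at 140 °C triggers the aromatic propargyl Claisen rearrangement to the only free ortho carbon, a 1,5-hydrogen shift and oxa-6π electrocyclisation, and the route is rejoined at 11.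

Second is step 7, where the enantioselectivity for an α-aryl aldehyde carrying a benzyl-type second substituent and an ortho-oxygenated aryl ring is untested. The fallback sets out from 13: NaBH4 (MeOH, 0 °C) gives the racemic diol 2-[3-hydroxy-2-[5-(methoxymethoxy)-2,2-dimethyl-2H-chromen-8-yl]propyl]-5-(methoxymethoxy)-4-(3-methylbut-2-en-1-yl)phenol F3. Its enantiomers are separated by preparative chiral supercritical-fluid chromatography (amylose tris(3,5-dimethylphenylcarbamate) phase, CO2/MeOH), and the R enantiomer is 15, where the route is rejoined.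

Third is step 6, where the copper hydride may be slow on the α-aryl coumarin or the two hydride stages may interfere in one flask. The fallback sets out from 11: magnesium turnings in MeOH (0 °C → rt) reduce the conjugated C=C by electron transfer while methoxide opens the lactone, giving racemic methyl 3-[2-hydroxy-4-(methoxymethoxy)-5-(3-methylbut-2-en-1-yl)phenyl]-2-[5-(methoxymethoxy)-2,2-dimethyl-2H-chromen-8-yl]propanoate F2. Treating F2 with i-Bu2AlH (2.2 equiv, toluene, −78 °C; the first equivalent is taken up by the phenol) reduces the ester to the aldehyde, which closes on work-up to the lactol, and the route is rejoined at 13.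

**Further compounds**
F1 | step 5 | 7-(methoxymethoxy)-3-[4-(methoxymethoxy)-2-(2-methylbut-3-yn-2-yloxy)phenyl]-6-(3-methylbut-2-en-1-yl)-2H-chromen-2-one | O=c1oc2cc(OCOC)c(CC=C(C)C)cc2cc1-c1ccc(OCOC)cc1OC(C)(C)C#C
F2 | step 6 | methyl 3-[2-hydroxy-4-(methoxymethoxy)-5-(3-methylbut-2-en-1-yl)phenyl]-2-[5-(methoxymethoxy)-2,2-dimethyl-2H-chromen-8-yl]propanoate (racemic) | COC(=O)C(Cc1cc(CC=C(C)C)c(OCOC)cc1O)c1ccc(OCOC)c2c1OC(C)(C)C=C2
F3 | step 7 | 2-[3-hydroxy-2-[5-(methoxymethoxy)-2,2-dimethyl-2H-chromen-8-yl]propyl]-5-(methoxymethoxy)-4-(3-methylbut-2-en-1-yl)phenol (racemic) | OCC(c1ccc(OCOC)c2c1OC(C)(C)C=C2)Cc1cc(CC=C(C)C)c(OCOC)cc1O
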